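Readings and results were computed on assumed constants; scatter was added.

Read at 25 min, each flask has stood 5.00 min past the end of its feed, so what does that interval cost in target?

| flask | substrate | reagent | catalyst | remark | time |
|---|---|---|---|---|---|
| ash | 29 mM | 6.1 mM (fed, over 20 min) | 0.73 mM | run made earlier |  |
| alder | 29 mM | 100 mM (fed, over 20 min) | 0.73 mM | run made earlier |  |
| Saturday's | 29 mM | 8.00 mM (fed, over 20 min) | 0.73 mM |  | 25 min |
| Friday's | 29 mM | 15.0 mM (fed, over 20 min) | 0.73 mM |  | 25 min |
| Tuesday's | 29 mM | 30.0 mM (fed, over 20 min) | 0.73 mM |  | 25 min |
| Wednesday's | 29 mM | 60.0 mM (fed, over 20 min) | 0.73 mM |  | 25 min |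
| Monday's | 29 mM | 120 mM (fed, over 20 min) | 0.73 mM |  | 25 min |

- ash (time / min: target / %): 1.33: 0.6; 2.00: 1.1; 3.00: 1.6; 5.00: 3.3; 8.00: 5.5; 12.0: 8.2; 20.0: 12.0
- alder (time / min: target / %): 1.00: 3.5; 2.50: 16.0; 5.00: 42.0; 8.00: 62.7; 10.0: 67.8; 15.0: 61.3; 20.0: 52.3

(readings scatter by 0.5 percentage points)

- steps under discussion: substrate + reagent + catalyst -> target + catalyst; substrate <-> dormant form; target + catalyst <-> isomer of the product + catalyst
- "hardly changes" means that all values lie within two and a half points (for a concentration: within two and a half percent of the largest)

1. amount of target at the end, in percent of the substrate charged for Saturday's, Friday's, Tuesday's, Wednesday's, Monday's, in this order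
2. how that number moves from the first to the last of them (rises all the way / hardly changes / rises, then falls / falls, then rises / falls all the way)

The steps under discussion: substrate, reagent and catalyst give target; substrate exchanges with the dormant form; target exchanges with the isomer of the product over the catalyst.

Where can the loss be read? In the alder run, whose target falls from 61.3% at 15.0 min to 52.3% at 20.0 min. Taken as pseudo-first-order, that is a net loss constant of 0.0318 /min, a reading with its scatter.

What does it give a new flask? The tail factor, the fraction of target at the end of the feed that is still there at the reading once making has faded against loss: 0.853.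

Does it travel? Catalyst is the same in the alder run and in Monday's, and Monday's charge is larger. So I take the alder reading at 20.0 min as Monday's stand-in and reckon 44.6%.

And the weak spot? The factor counts no making, so I do not use it where I expect making to continue, as in Saturday's. Saturday's charge is 27.6% of the substrate, which makes reagent the limiting reagent. At 20.0 min the ash run held 12.0% of the 21.0% its charge allowed, and that share, carried over to Saturday's reading as my estimate, gives about 15.7%.

So does the row turn? The alder run's highest reading is 67.8% at 10.0 min. I expect Wednesday's smaller charge to bring its peak later and to end above Monday's, so I commit to a rise, then a fall.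

The forecast gives 17%, 30%, 47%, 51%, 43%: rises, then falls. Its ground for the loss: “Its later fall shows target isomerising at about 0.03 min⁻¹.”

The flasks give 16.5%, 29.8%, 46.3%, 46.5%, 44.0%: rises, then falls.

substrate + reagent + catalyst → target + catalyst, rate k1*[substrate]*[reagent]*[catalyst]/(1 + ([substrate]/sat1)) (0.0640 M, k = 600 /M²/s); substrate ⇌ dormant form (K = 0.900, k = 5.40 × 10⁻⁴ /s); target + catalyst ⇌ isomer of the product + catalyst, rate k3*[catalyst]*[target] forward; the back reaction follows from the equilibrium constant (K = 13.0, k = 0.920 /M/s) The row turns at 39 mM of reagent, between Tuesday's and Wednesday's, where the forecast's 51% parts from the flask's 46.5%. Wednesday's holds 53.9% target at 20.0 min with substrate at 0.598%, and the tail factor turns that into 46.0%. Monday's holds 51.6% target at 20.0 min with substrate at 0.115%, which the factor turns into 44.0%, and Monday's reads 44.0%.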